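**Strategy.** The route rests on cutting the γ-butyrolactone between ring oxygen O1 and methylene C5 and reconnecting C5 to the carbonyl carbon C2, which turns the lactone into a 3-(arylmethyl)cyclobutanone. Before the C3 benzyl group is attached, lactone carbon C4 lies between two CH2 groups (C3 and C5), so this cyclobutanone is prochiral: one catalytic asymmetric Baeyer–Villiger oxidation expands the four-membered ring to the lactone and creates the C4 stereocenter. Its precursor already carries the complete open 1,2-diarylpropane-1,3-diol arm, silyl-protected; the dihydrobenzofuran arm is added afterwards by trans-selective enolate benzylation. Both arms come from one auxiliary-controlled anti-aldol adduct.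

Key step: step 9

Assumption: compounds 9 and 14 are taken as catalogue compounds; of the two antipodes of the N,N′-dioxide ligand, step 9 uses the one that delivers the (S)-lactone, its sense of induction being established in a trial run on 3-benzylcyclobutanone.

Abbreviations: TBS = tert-butyldimethylsilyl (TBSO = its silyloxy substituent), TMS = trimethylsilyl.

**Common steps (both arms)**

Step 1
Reactants: 1 2-allyl-6-methoxyphenol (ortho-eugenol)
Product: 2 2-allyl-4-bromo-6-methoxyphenol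
Conditions: NBS, MeCN, −20 → 0 °C
Reagents that add atoms: N-bromosuccinimide O=C1CCC(=O)N1Br
Why: Electrophilic aromatic bromination, in which the free hydroxyl directs bromine to its only open para position and the phenol ring reacts far faster than the isolated terminal alkene.

Step 2
Reactants: 2 2-allyl-4-bromo-6-methoxyphenol
Product: 3 (2-allyl-4-bromo-6-methoxyphenoxy)(tert-butyl)dimethylsilane
Conditions: TBSCl, imidazole, DMF, rt
Reagents that add atoms: tert-butyldimethylsilyl chloride CC(C)(C)[Si](C)(C)Cl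
Why: Standard imidazole-promoted O-silylation of a phenol, giving an ether that withstands ozone, amide bases, hydride and palladium chemistry.

Step 3
Reactants: 3 (2-allyl-4-bromo-6-methoxyphenoxy)(tert-butyl)dimethylsilane
Product: 5 2-[5-bromo-2-(TBSO)-3-methoxyphenyl]acetic acid, via arylacetaldehyde 4 (not isolated)
Conditions: O3, MeCN/H2O (9:1), 0 °C; then NaClO2, NaH2PO4, 2-methyl-2-butene, 0 °C → rt
Reagents that add atoms: ozone [O-][O+]=O; water O; sodium chlorite [Na+].[O-]Cl=O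
Why: Ozonolysis of the terminal alkene in wet solvent (water captures the carbonyl oxide and releases the aldehyde directly) followed in the same flask by Pinnick oxidation, the alkene being far more reactive toward ozone than the brominated arene.

Step 4
Reactants: 5 2-[5-bromo-2-(TBSO)-3-methoxyphenyl]acetic acid; 6 (S)-4-benzyloxazolidin-2-one
Product: 8 (S)-4-benzyl-3-{2-[5-bromo-2-(TBSO)-3-methoxyphenyl]acetyl}oxazolidin-2-one, via mixed pivalic anhydride 7 (not isolated)
Conditions: PivCl, Et3N, THF, −20 °C; then 6, LiCl, rt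
Reagents that add atoms: none
Why: Mixed-anhydride N-acylation of the oxazolidinone under mild LiCl/amine conditions, where attack occurs at the unhindered arylacetyl carbonyl and not at the pivaloyl carbonyl.

Step 5
Reactants: 8 (S)-4-benzyl-3-{2-[5-bromo-2-(TBSO)-3-methoxyphenyl]acetyl}oxazolidin-2-one; 9 4-(TBSO)-3-methoxybenzaldehyde
Product: 10 (S)-4-benzyl-3-{(2R,3S)-2-[5-bromo-2-(TBSO)-3-methoxyphenyl]-3-[4-(TBSO)-3-methoxyphenyl]-3-(trimethylsilyloxy)propanoyl}oxazolidin-2-one
Conditions: MgCl2 (20 mol %), Et3N, Me3SiCl, EtOAc, rt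
Reagents that add atoms: chlorotrimethylsilane C[Si](C)(C)Cl
Why: Evans magnesium-halide-catalysed direct anti-aldol, in which the MgCl2-chelated Z-enolate of the (S)-benzyl imide is attacked on the face remote from the benzyl group and silyl capture of the aldolate makes the addition irreversible, setting the aryl-bearing carbon (2R in the imide) and the anti carbinol carbon (3S).

Step 6
Reactants: 10 the TMS-protected anti-aldol imide
Product: 12 (1S,2S)-2-[5-bromo-2-(TBSO)-3-methoxyphenyl]-1-[4-(TBSO)-3-methoxyphenyl]propane-1,3-diol, via mono-TMS alcohol 11 (not isolated)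
Conditions: LiBH4, MeOH (1 equiv), THF, 0 °C; then 1 M HCl, THF, 0 °C work-up
Reagents that add atoms: none
Why: Reductive cleavage of the auxiliary by hydride attack at the exocyclic imide carbonyl gives the primary alcohol without touching either stereocenter, and the labile trimethylsilyl ether is hydrolysed in the brief acidic work-up while the aryl TBS ethers stay.

**Open arm and lactone**

Step 7
Reactants: 12 the (1S,2S)-diol
Product: 13 (1S,2S)-1,3-bis(TBSO)-2-[5-bromo-2-(TBSO)-3-methoxyphenyl]-1-[4-(TBSO)-3-methoxyphenyl]propane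
Conditions: TBSOTf, 2,6-lutidine, CH2Cl2, −78 → 0 °C
Reagents that add atoms: tert-butyldimethylsilyl triflate CC(C)(C)[Si](C)(C)OS(=O)(=O)C(F)(F)F
Why: Silyl triflate with a hindered base silylates both the primary and the hindered benzylic secondary hydroxyl, the lutidine buffer preventing ionisation of the benzylic carbinol.

Step 8
Reactants: 13 the tetrakis-TBS aryl bromide; 14 3-(bromomethyl)cyclobutan-1-one
Product: 16 3-{3-[(1S,2S)-1,3-bis(TBSO)-1-(4-TBSO-3-methoxyphenyl)propan-2-yl]-4-TBSO-5-methoxybenzyl}cyclobutan-1-one, via alkylzinc bromide 15 (not isolated)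
Conditions: 14, Zn dust, LiCl, THF, 40 °C; then 13, Pd(OAc)2, SPhos, THF, 50 °C
Reagents that add atoms: none
Why: Negishi sp3–sp2 cross-coupling, in which the primary alkylzinc bromide tolerates its own ketone and the silyl ethers, the unhindered aryl bromide adds oxidatively to SPhos-ligated zerovalent palladium, and reductive elimination outpaces β-hydride elimination.

Step 9
Reactants: 16 the 3-(arylmethyl)cyclobutanone
Product: 18 (S)-4-{3-[(1S,2S)-1,3-bis(TBSO)-1-(4-TBSO-3-methoxyphenyl)propan-2-yl]-4-TBSO-5-methoxybenzyl}dihydrofuran-2(3H)-one, via Criegee adduct 17 (not isolated)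
Conditions: Sc(OTf)3 (5 mol %), chiral N,N′-dioxide ligand (6 mol %), mCPBA, EtOAc, −20 °C
Reagents that add atoms: meta-chloroperoxybenzoic acid O=C(OO)c1cccc(Cl)c1
Why: The Sc(OTf)3–N,N′-dioxide complex binds the ketone, mCPBA adds to give Criegee adduct 17, and one of the two ring CH2 groups shifts from carbon to the proximal peroxide oxygen with loss of 3-chlorobenzoate, which forms the O1–C5 bond. The closest known reaction is the catalytic asymmetric Baeyer–Villiger desymmetrisation of prochiral 3-benzylcyclobutanones to β-benzyl-γ-butyrolactones. The five-membered lactone closes by ring expansion (1,2-shift of C5 from carbon to oxygen, four- to five-membered, driven by release of cyclobutanone strain), not by an exo or endo cyclisation. The new stereocenter C4 arises because the chiral ligand sphere decides which of the two locally enantiotopic methylene groups lies antiperiplanar to the O–O bond and migrates, while the existing stereocenters of the diol arm are remote and should not interfere. The step needs methylene-group selectivity (catalyst control, with no regiochemical issue because both α-carbons are CH2) and chemoselectivity for the ketone over the silyloxyarenes, which the high carbonyl reactivity of the strained cyclobutanone at −20 °C secures.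

**Dihydrobenzofuran arm**

Step 10
Reactants: 12 the (1S,2S)-diol
Product: 20 4-[(2R,3S)-5-bromo-3-(hydroxymethyl)-7-methoxy-2,3-dihydrobenzofuran-2-yl]-2-methoxyphenol, via tetraol 19 (not isolated)
Conditions: Bu4NF (2.2 equiv), THF, 0 °C; then TsOH·H2O (3 equiv), rt
Reagents that add atoms: none
Why: Fluoride frees both phenols and acid then ionises the para-hydroxybenzylic alcohol to a para-quinone methide that the ortho-phenol captures in a 5-exo-trig closure (biomimetic phenylcoumaran formation), so that the untouched (S) carbon next to the planar benzylic carbon dictates the new C2 center and places the aryl group trans to CH2OH (2R,3S), the thermodynamically preferred and reversibly reached isomer.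

Step 11
Reactants: 20 the dihydrobenzofuran phenol-alcohol
Product: 21 (2R,3S)-5-bromo-3-(TBSO-methyl)-2-(4-TBSO-3-methoxyphenyl)-7-methoxy-2,3-dihydrobenzofuran
Conditions: TBSCl (2.5 equiv), imidazole, DMF, rt
Reagents that add atoms: tert-butyldimethylsilyl chloride CC(C)(C)[Si](C)(C)Cl
Why: Standard silylation protects the phenol and the primary alcohol in one operation.

Step 12
Reactants: 21 the bis-TBS aryl bromide
Product: 22 [(2R,3S)-3-(TBSO-methyl)-2-(4-TBSO-3-methoxyphenyl)-7-methoxy-2,3-dihydrobenzofuran-5-yl]methanol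
Conditions: Bu3SnCH2OH, Pd(PPh3)4, 1,4-dioxane, 100 °C
Reagents that add atoms: (tributylstannyl)methanol CCCC[Sn](CCCC)(CCCC)CO
Why: Migita–Kosugi–Stille hydroxymethylation transfers the CH2OH group from tin to the arylpalladium bromide under neutral conditions that leave the silyl ethers and the benzylic ring C–O bond untouched.

Step 13
Reactants: 22 the benzylic alcohol
Product: 23 (2R,3S)-5-(bromomethyl)-3-(TBSO-methyl)-2-(4-TBSO-3-methoxyphenyl)-7-methoxy-2,3-dihydrobenzofuran
Conditions: CBr4, PPh3, CH2Cl2, 0 °C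
Reagents that add atoms: carbon tetrabromide BrC(Br)(Br)Br
Why: Appel bromination of the primary benzylic alcohol under near-neutral conditions gives the reactive para-alkoxybenzyl bromide, which is used at once.

**Union and deprotection**

Step 14
Reactants: 18 the (S)-lactone; 23 the benzylic bromide
Product: 25 the hexakis-TBS ether of the target with (3S,4S)-lactone, via lithium enolate 24 (not isolated)
Conditions: LiN(SiMe3)2, THF, −78 °C; then 23, DMPU, −78 → −40 °C
Reagents that add atoms: none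
Why: Lithium enolate alkylation of a β-substituted γ-butyrolactone, in which the benzylic bromide approaches the enolate face opposite the C4 arylmethyl group and so gives the 3,4-trans (3S,4S) lactone, as in classical dibenzylbutyrolactone lignan syntheses.

Step 15
Reactants: 25 the hexakis-TBS ether
Product: 26 (3S,4S)-3-{[(2R,3S)-3-(hydroxymethyl)-2-(4-hydroxy-3-methoxyphenyl)-7-methoxy-2,3-dihydrobenzofuran-5-yl]methyl}-4-{3-[(1S,2S)-1,3-dihydroxy-1-(4-hydroxy-3-methoxyphenyl)propan-2-yl]-4-hydroxy-5-methoxybenzyl}dihydrofuran-2(3H)-one (CNP0199264.1)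
Conditions: Bu4NF/AcOH (1:1, excess), THF, 0 °C → 40 °C
Reagents that add atoms: none
Why: Fluoride-mediated global desilylation buffered with acetic acid removes all six silyl groups while avoiding both acid-induced ionisation of the benzylic carbinol (which would close a second dihydrobenzofuran) and base-induced quinone methide formation or lactone opening.

**Compound list**

1 | 2-allyl-6-methoxyphenol (ortho-eugenol) | C=CCc1cccc(OC)c1O | starting material
2 | 2-allyl-4-bromo-6-methoxyphenol | C=CCc1cc(Br)cc(OC)c1O | intermediate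
3 | (2-allyl-4-bromo-6-methoxyphenoxy)(tert-butyl)dimethylsilane | C=CCc1cc(Br)cc(OC)c1O[Si](C)(C)C(C)(C)C | intermediate
4 | 2-[5-bromo-2-(TBSO)-3-methoxyphenyl]acetaldehyde (not isolated) | O=CCc1cc(Br)cc(OC)c1O[Si](C)(C)C(C)(C)C | intermediate
5 | 2-[5-bromo-2-(TBSO)-3-methoxyphenyl]acetic acid | OC(=O)Cc1cc(Br)cc(OC)c1O[Si](C)(C)C(C)(C)C | intermediate
6 | (S)-4-benzyloxazolidin-2-one | O=C1OC[C@H](Cc2ccccc2)N1 | starting material
7 | mixed anhydride of 5 with pivalic acid (not isolated) | CC(C)(C)C(=O)OC(=O)Cc1cc(Br)cc(OC)c1O[Si](C)(C)C(C)(C)C | intermediate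
8 | (S)-4-benzyl-3-{2-[5-bromo-2-(TBSO)-3-methoxyphenyl]acetyl}oxazolidin-2-one | O=C1OC[C@H](Cc2ccccc2)N1C(=O)Cc1cc(Br)cc(OC)c1O[Si](C)(C)C(C)(C)C | intermediate
9 | 4-(TBSO)-3-methoxybenzaldehyde | COc1cc(C=O)ccc1O[Si](C)(C)C(C)(C)C | starting material
10 | (S)-4-benzyl-3-{(2R,3S)-2-[5-bromo-2-(TBSO)-3-methoxyphenyl]-3-[4-(TBSO)-3-methoxyphenyl]-3-(trimethylsilyloxy)propanoyl}oxazolidin-2-one | COc1cc([C@@H](O[Si](C)(C)C)[C@H](C(=O)N2[C@@H](Cc3ccccc3)COC2=O)c2cc(Br)cc(OC)c2O[Si](C)(C)C(C)(C)C)ccc1O[Si](C)(C)C(C)(C)C | intermediate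
11 | (2S,3S)-2-[5-bromo-2-(TBSO)-3-methoxyphenyl]-3-[4-(TBSO)-3-methoxyphenyl]-3-(trimethylsilyloxy)propan-1-ol (not isolated) | COc1cc([C@@H](O[Si](C)(C)C)[C@H](CO)c2cc(Br)cc(OC)c2O[Si](C)(C)C(C)(C)C)ccc1O[Si](C)(C)C(C)(C)C | intermediate
12 | (1S,2S)-2-[5-bromo-2-(TBSO)-3-methoxyphenyl]-1-[4-(TBSO)-3-methoxyphenyl]propane-1,3-diol | COc1cc([C@@H](O)[C@H](CO)c2cc(Br)cc(OC)c2O[Si](C)(C)C(C)(C)C)ccc1O[Si](C)(C)C(C)(C)C | intermediate
13 | (1S,2S)-1,3-bis(TBSO)-2-[5-bromo-2-(TBSO)-3-methoxyphenyl]-1-[4-(TBSO)-3-methoxyphenyl]propane | COc1cc([C@@H](O[Si](C)(C)C(C)(C)C)[C@H](CO[Si](C)(C)C(C)(C)C)c2cc(Br)cc(OC)c2O[Si](C)(C)C(C)(C)C)ccc1O[Si](C)(C)C(C)(C)C | intermediate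
14 | 3-(bromomethyl)cyclobutan-1-one | O=C1CC(CBr)C1 | starting material
15 | [(3-oxocyclobutyl)methyl]zinc bromide (not isolated) | O=C1CC(C[Zn]Br)C1 | intermediate
16 | 3-{3-[(1S,2S)-1,3-bis(TBSO)-1-(4-TBSO-3-methoxyphenyl)propan-2-yl]-4-TBSO-5-methoxybenzyl}cyclobutan-1-one | COc1cc([C@@H](O[Si](C)(C)C(C)(C)C)[C@H](CO[Si](C)(C)C(C)(C)C)c2cc(CC3CC(=O)C3)cc(OC)c2O[Si](C)(C)C(C)(C)C)ccc1O[Si](C)(C)C(C)(C)C | intermediate
17 | Criegee adduct of 16: 1-hydroxy-1-(3-chlorobenzoylperoxy)cyclobutane (not isolated) | COc1cc([C@@H](O[Si](C)(C)C(C)(C)C)[C@H](CO[Si](C)(C)C(C)(C)C)c2cc(CC3CC(O)(OOC(=O)c4cccc(Cl)c4)C3)cc(OC)c2O[Si](C)(C)C(C)(C)C)ccc1O[Si](C)(C)C(C)(C)C | intermediate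
18 | (S)-4-{3-[(1S,2S)-1,3-bis(TBSO)-1-(4-TBSO-3-methoxyphenyl)propan-2-yl]-4-TBSO-5-methoxybenzyl}dihydrofuran-2(3H)-one | COc1cc([C@@H](O[Si](C)(C)C(C)(C)C)[C@H](CO[Si](C)(C)C(C)(C)C)c2cc(C[C@@H]3COC(=O)C3)cc(OC)c2O[Si](C)(C)C(C)(C)C)ccc1O[Si](C)(C)C(C)(C)C | intermediate
19 | (1S,2S)-2-(5-bromo-2-hydroxy-3-methoxyphenyl)-1-(4-hydroxy-3-methoxyphenyl)propane-1,3-diol (not isolated) | COc1cc([C@@H](O)[C@H](CO)c2cc(Br)cc(OC)c2O)ccc1O | intermediate
20 | 4-[(2R,3S)-5-bromo-3-(hydroxymethyl)-7-methoxy-2,3-dihydrobenzofuran-2-yl]-2-methoxyphenol | Brc1cc(OC)c2c(c1)[C@@H](CO)[C@H](c1ccc(O)c(OC)c1)O2 | intermediate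
21 | (2R,3S)-5-bromo-3-(TBSO-methyl)-2-(4-TBSO-3-methoxyphenyl)-7-methoxy-2,3-dihydrobenzofuran | Brc1cc(OC)c2c(c1)[C@@H](CO[Si](C)(C)C(C)(C)C)[C@H](c1ccc(O[Si](C)(C)C(C)(C)C)c(OC)c1)O2 | intermediate
22 | [(2R,3S)-3-(TBSO-methyl)-2-(4-TBSO-3-methoxyphenyl)-7-methoxy-2,3-dihydrobenzofuran-5-yl]methanol | OCc1cc(OC)c2c(c1)[C@@H](CO[Si](C)(C)C(C)(C)C)[C@H](c1ccc(O[Si](C)(C)C(C)(C)C)c(OC)c1)O2 | intermediate
23 | (2R,3S)-5-(bromomethyl)-3-(TBSO-methyl)-2-(4-TBSO-3-methoxyphenyl)-7-methoxy-2,3-dihydrobenzofuran | BrCc1cc(OC)c2c(c1)[C@@H](CO[Si](C)(C)C(C)(C)C)[C@H](c1ccc(O[Si](C)(C)C(C)(C)C)c(OC)c1)O2 | intermediate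
24 | lithium enolate of 18, (S) at C4 (not isolated) | COc1cc([C@@H](O[Si](C)(C)C(C)(C)C)[C@H](CO[Si](C)(C)C(C)(C)C)c2cc(C[C@@H]3COC(O[Li])=C3)cc(OC)c2O[Si](C)(C)C(C)(C)C)ccc1O[Si](C)(C)C(C)(C)C | intermediate
25 | hexakis-TBS ether of the target, (3S,4S)-lactone, (2R,3S)-dihydrobenzofuran, (1S,2S)-diol arm | COc1cc([C@@H](O[Si](C)(C)C(C)(C)C)[C@H](CO[Si](C)(C)C(C)(C)C)c2cc(C[C@@H]3COC(=O)[C@H]3Cc3cc(OC)c4c(c3)[C@@H](CO[Si](C)(C)C(C)(C)C)[C@H](c3ccc(O[Si](C)(C)C(C)(C)C)c(OC)c3)O4)cc(OC)c2O[Si](C)(C)C(C)(C)C)ccc1O[Si](C)(C)C(C)(C)C | intermediate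
26 | (3S,4S)-3-{[(2R,3S)-3-(hydroxymethyl)-2-(4-hydroxy-3-methoxyphenyl)-7-methoxy-2,3-dihydrobenzofuran-5-yl]methyl}-4-{3-[(1S,2S)-1,3-dihydroxy-1-(4-hydroxy-3-methoxyphenyl)propan-2-yl]-4-hydroxy-5-methoxybenzyl}dihydrofuran-2(3H)-one | COc1cc([C@@H](O)[C@H](CO)c2cc(C[C@@H]3COC(=O)[C@H]3Cc3cc(OC)c4c(c3)[C@@H](CO)[C@H](c3ccc(O)c(OC)c3)O4)cc(OC)c2O)ccc1O | target

**Step count and risks**

Total: 15 steps. Longest linear sequence: 12 steps (steps 1–6, 10–13, 14, 15); the other branch (steps 1–9, 14, 15) is 11 steps.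

Steps most likely to fail:

1. Step 9. The catalyst may discriminate poorly between the two ring methylene groups on this large, lipophilic substrate, giving a mixture of C4 epimers or the wrong sense of induction, and the peracid may slowly oxidise the silyloxyarenes. Fallback from 16, back at 18: enantioselective deprotonation of 16 with C2-symmetric lithium bis(1-phenylethyl)amide (whichever antipode gives the (S) series) in the presence of Me3SiCl (THF, −100 °C) should give the (S)-configured trimethylsilyl enol ether of 16 F1. Ozonolysis of the enol ether double bond (O3, CH2Cl2/MeOH, −78 °C) with NaBH4 work-up opens the four-membered ring to the (S)-3-(hydroxymethyl)-4-arylbutanoic acid F2. Mitsunobu cyclodehydration (PPh3, DIAD, THF, 0 °C) then closes the lactone by carboxylate displacement at the activated CH2 carbon, again forming the O1–C5 bond, to give 18.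

2. Step 5. With the more acidic and bulkier arylacetyl imide the anti/syn and facial selectivity may be poor, and retro-aldol equilibration may erode it before silyl capture. Fallback from 5, back at 13 (open arm) and at 20 (other arm):
   - Acid 5 is coupled (PivCl, Et3N, LiCl) with (R)-4-benzyloxazolidin-2-one to the antipodal-auxiliary imide F3.
   - The dibutylboron syn-aldol (Bu2BOTf, iPr2NEt, CH2Cl2, −78 → 0 °C) with 9 should give the Evans syn adduct F4, which has the configuration of 10 at the aryl-bearing carbon and the opposite configuration at the carbinol carbon.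
   - LiBH4 gives the syn (1R,2S)-diol F5.
   - For the dihydrobenzofuran arm, F5 is put through the conditions of step 10; the epimeric tetraol F6 (not isolated) loses its carbinol configuration in the quinone methide and converges on 20.
   - For the open arm, the primary hydroxyl of F5 is silylated (TBSCl, imidazole) to the (1R,2S)-mono-TBS ether F7, and the benzylic alcohol is oxidised (Dess–Martin periodinane, NaHCO3) to the (S)-ketone F8.
   - Corey–Bakshi–Shibata reduction (2-methyl-CBS-oxazaborolidine, BH3·SMe2, −30 °C, aryl as the large group; catalyst antipode chosen for the (1S) carbinol) should give the (1S,2S)-alcohol F9, which TBSOTf/2,6-lutidine converts into 13.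

3. Step 10. After ionisation the cation may lose formaldehyde or a proton (stilbene formation) instead of closing the ring, or trans control may be incomplete. Fallback from 12, back at 20: selective acetylation of the primary hydroxyl (AcCl, 2,4,6-collidine, CH2Cl2, −78 °C) gives the (2S,3S)-monoacetate F10, and buffered fluoride (Bu4NF/AcOH, THF) frees both phenols to give the bis-phenol acetate F11. Mitsunobu ring closure under neutral conditions (PPh3, DIAD, THF, 0 °C) activates the benzylic hydroxyl, which the ortho-phenol displaces with inversion, giving the trans-(2R,3S)-dihydrobenzofuran acetate F12. Methanolysis (K2CO3, MeOH) returns 20.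

Further compounds
F1 | step 9 | (S)-configured trimethylsilyl enol ether of 16, 3-(arylmethyl)-1-(trimethylsilyloxy)cyclobut-1-ene | COc1cc([C@@H](O[Si](C)(C)C(C)(C)C)[C@H](CO[Si](C)(C)C(C)(C)C)c2cc(C[C@@H]3C=C(O[Si](C)(C)C)C3)cc(OC)c2O[Si](C)(C)C(C)(C)C)ccc1O[Si](C)(C)C(C)(C)C
F2 | step 9 | (S)-3-(hydroxymethyl)-4-{3-[(1S,2S)-1,3-bis(TBSO)-1-(4-TBSO-3-methoxyphenyl)propan-2-yl]-4-TBSO-5-methoxyphenyl}butanoic acid | COc1cc([C@@H](O[Si](C)(C)C(C)(C)C)[C@H](CO[Si](C)(C)C(C)(C)C)c2cc(C[C@@H](CC(=O)O)CO)cc(OC)c2O[Si](C)(C)C(C)(C)C)ccc1O[Si](C)(C)C(C)(C)C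
F3 | step 5 | (R)-4-benzyl-3-{2-[5-bromo-2-(TBSO)-3-methoxyphenyl]acetyl}oxazolidin-2-one | O=C1OC[C@@H](Cc2ccccc2)N1C(=O)Cc1cc(Br)cc(OC)c1O[Si](C)(C)C(C)(C)C
F4 | step 5 | (R)-4-benzyl-3-{(2R,3R)-2-[5-bromo-2-(TBSO)-3-methoxyphenyl]-3-hydroxy-3-[4-(TBSO)-3-methoxyphenyl]propanoyl}oxazolidin-2-one | COc1cc([C@H](O)[C@H](C(=O)N2[C@H](Cc3ccccc3)COC2=O)c2cc(Br)cc(OC)c2O[Si](C)(C)C(C)(C)C)ccc1O[Si](C)(C)C(C)(C)C
F5 | step 5 | (1R,2S)-2-[5-bromo-2-(TBSO)-3-methoxyphenyl]-1-[4-(TBSO)-3-methoxyphenyl]propane-1,3-diol | COc1cc([C@H](O)[C@H](CO)c2cc(Br)cc(OC)c2O[Si](C)(C)C(C)(C)C)ccc1O[Si](C)(C)C(C)(C)C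
F6 | step 5 | (1R,2S)-2-(5-bromo-2-hydroxy-3-methoxyphenyl)-1-(4-hydroxy-3-methoxyphenyl)propane-1,3-diol | COc1cc([C@H](O)[C@H](CO)c2cc(Br)cc(OC)c2O)ccc1O
F7 | step 5 | (1R,2S)-2-[5-bromo-2-(TBSO)-3-methoxyphenyl]-3-(TBSO)-1-[4-(TBSO)-3-methoxyphenyl]propan-1-ol | COc1cc([C@H](O)[C@H](CO[Si](C)(C)C(C)(C)C)c2cc(Br)cc(OC)c2O[Si](C)(C)C(C)(C)C)ccc1O[Si](C)(C)C(C)(C)C
F8 | step 5 | (S)-2-[5-bromo-2-(TBSO)-3-methoxyphenyl]-3-(TBSO)-1-[4-(TBSO)-3-methoxyphenyl]propan-1-one | COc1cc(C(=O)[C@H](CO[Si](C)(C)C(C)(C)C)c2cc(Br)cc(OC)c2O[Si](C)(C)C(C)(C)C)ccc1O[Si](C)(C)C(C)(C)C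
F9 | step 5 | (1S,2S)-2-[5-bromo-2-(TBSO)-3-methoxyphenyl]-3-(TBSO)-1-[4-(TBSO)-3-methoxyphenyl]propan-1-ol | COc1cc([C@@H](O)[C@H](CO[Si](C)(C)C(C)(C)C)c2cc(Br)cc(OC)c2O[Si](C)(C)C(C)(C)C)ccc1O[Si](C)(C)C(C)(C)C
F10 | step 10 | (2S,3S)-2-[5-bromo-2-(TBSO)-3-methoxyphenyl]-3-hydroxy-3-[4-(TBSO)-3-methoxyphenyl]propyl acetate | COc1cc([C@@H](O)[C@H](COC(C)=O)c2cc(Br)cc(OC)c2O[Si](C)(C)C(C)(C)C)ccc1O[Si](C)(C)C(C)(C)C
F11 | step 10 | (2S,3S)-2-(5-bromo-2-hydroxy-3-methoxyphenyl)-3-hydroxy-3-(4-hydroxy-3-methoxyphenyl)propyl acetate | COc1cc([C@@H](O)[C@H](COC(C)=O)c2cc(Br)cc(OC)c2O)ccc1O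
F12 | step 10 | [(2R,3S)-5-bromo-2-(4-hydroxy-3-methoxyphenyl)-7-methoxy-2,3-dihydrobenzofuran-3-yl]methyl acetate | Brc1cc(OC)c2c(c1)[C@@H](COC(C)=O)[C@H](c1ccc(O)c(OC)c1)O2
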